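**Plan**

1. Numbering: ring A = C1, C2, C3 (O-angeloyl), C4 (C15 ester), C5 (C14 methyl), C10 (H); ring B = C5, C6, C7 (arm C11–C13), C8 (ketone), C9, C10. Retrosynthetic cuts, in order: O3–acyl; C7–C11; C6–C7 and C7–C8 (C7 excised); C5–C14; C5–C10, C6–C8 and C8–C9 (C8 = CO); C3–C4.
2. Enabling feature: ring B holds a C6=C7–C8(=O) enone whose substituted carbon C7 lies between C6 and C8. This is what a dibromocyclopropanated cyclopentanone enol ether opens to, so C7 can be inserted last into the five-membered ring C5–C6–C8–C9–C10 of a cis-hydrindanone that already carries C3, C4, C5 and C10.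
3. Forward order: the C3–C4 bond joins a four-carbon alkynyl unit to pent-4-enal; a Pauson–Khand reaction closes ring A and the cyclopentenone together; methyl cuprate addition at C5 with silyl trapping gives the C6=C8 enol ether; dibromocarbene enlarges the five-membered ring to ring B; C15 is oxidised to the ester, the C7 bromide is coupled, and the angelate goes on last.
4. Stereochemistry: C4 from a lipase-resolved (S)-propargylic mesylate by chirality transfer through an allenylzinc; C3 by the anti selectivity of that addition; C10 in the Pauson–Khand closure under control of C3/C4; C5 by cis-hydrindane-forming conjugate addition; C11 by a chiral nickel catalyst; the Z-alkene from angelic acid.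

Key step: step 8

Assumption: the lipase in step 2 is taken to follow the usual secondary-alcohol model (CH2OPMB large, ethynyl medium), so the unreacted alcohol is the (S)-enantiomer; if the preference were reversed, the acetate would be methanolysed instead.

**Step 1**
Reactants: 1 2-[(4-methoxyphenyl)methoxy]acetaldehyde; 2 ethynylmagnesium bromide
Product: 3 rac-1-[(4-methoxyphenyl)methoxy]but-3-yn-2-ol
Conditions: THF, −78 → 0 °C; aq. NH4Cl
Reagents that add atoms: none
Why: Grignard addition of the acetylide to the aldehyde gives the propargylic alcohol without stereocontrol, which is acceptable because the carbinol centre is resolved in step 2.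

**Step 2**
Reactants: 3 rac-1-[(4-methoxyphenyl)methoxy]but-3-yn-2-ol
Product: 4 (2S)-1-[(4-methoxyphenyl)methoxy]but-3-yn-2-ol
Conditions: Amano lipase PS, vinyl acetate, MTBE, 30 °C, stopped shortly after half conversion; chromatography
Reagents that add atoms: none
Why: Lipase-catalysed kinetic resolution by irreversible transesterification should acylate the (R)-alcohol (Kazlauskas rule) and leave the (S)-alcohol 4, which is separated from the acetate.

**Step 3**
Reactants: 4 (2S)-1-[(4-methoxyphenyl)methoxy]but-3-yn-2-ol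
Product: 5 (2S)-1-[(4-methoxyphenyl)methoxy]but-3-yn-2-yl methanesulfonate
Conditions: MsCl, Et3N, CH2Cl2, −78 → 0 °C; used crude
Reagents that add atoms: methanesulfonyl chloride, CS(=O)(=O)Cl
Why: O-Sulfonylation (mesylation) of the secondary alcohol proceeds with retention at carbon and installs the leaving group needed for palladium(0).

**Step 4**
Reactants: 5 (2S)-1-[(4-methoxyphenyl)methoxy]but-3-yn-2-yl methanesulfonate; 6 pent-4-enal
Product: 8 (5R,6R)-6-{[(4-methoxyphenyl)methoxy]methyl}oct-1-en-7-yn-5-ol, via allenylzinc reagent 7 (not isolated)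
Conditions: Pd(OAc)2 (5 mol %), PPh3 (5 mol %), Et2Zn (3 equiv), THF, −78 → −20 °C; aq. NH4Cl
Reagents that add atoms: none
Why: Marshall–Tamaru propargylation: Pd(0) displaces the mesylate in an anti SN2′ sense, transmetallation gives the configurationally stable allenylzinc 7, and its addition to 6 through a closed six-membered SE2′ transition state transfers the mesylate chirality to C4 (R) and sets C3 (R) anti to the C4 arm because the aldehyde chain sits equatorial, any minor syn isomer being removable by chromatography.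

**Step 5**
Reactants: 8 (5R,6R)-6-{[(4-methoxyphenyl)methoxy]methyl}oct-1-en-7-yn-5-ol
Product: 9 tert-butyl{[(5R,6R)-6-{[(4-methoxyphenyl)methoxy]methyl}oct-1-en-7-yn-5-yl]oxy}dimethylsilane
Conditions: TBSOTf, 2,6-lutidine, CH2Cl2, −78 → 0 °C
Reagents that add atoms: tert-butyldimethylsilyl trifluoromethanesulfonate, CC(C)(C)[Si](C)(C)OS(=O)(=O)C(F)(F)F
Why: Silylation of the hindered secondary alcohol with the silyl triflate touches no stereocentre and gives a base-stable ether whose bulk later biases the ring closure.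

**Step 6**
Reactants: 9 tert-butyl{[(5R,6R)-6-{[(4-methoxyphenyl)methoxy]methyl}oct-1-en-7-yn-5-yl]oxy}dimethylsilane
Product: 11 (4R,5R,7aS)-5-[(tert-butyldimethylsilyl)oxy]-4-{[(4-methoxyphenyl)methoxy]methyl}-1,4,5,6,7,7a-hexahydro-2H-inden-2-one, via alkyne–hexacarbonyldicobalt complex 10 (not isolated)
Conditions: Co2(CO)8, CH2Cl2, rt; then n-BuSMe, ClCH2CH2Cl, 83 °C
Reagents that add atoms: dicobalt octacarbonyl, O=C=[Co](=C=O)(=C=O)(=C=O)[Co](=C=O)(=C=O)(=C=O)=C=O
Why: Intramolecular Pauson–Khand [2+2+1] cyclocarbonylation of the 1,7-enyne forms C5–C10, C8–C9 and C6–C8 in one operation, and C10 should be set by a chair-like alkene insertion with the C3 silyloxy group equatorial and the propargylic CH2OPMB arm axial, away from the cobalt-bound alkyne terminus, which places H10 cis to both substituents.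

**Step 7**
Reactants: 11 (4R,5R,7aS)-5-[(tert-butyldimethylsilyl)oxy]-4-{[(4-methoxyphenyl)methoxy]methyl}-1,4,5,6,7,7a-hexahydro-2H-inden-2-one
Product: 12 tert-butyl{[(3aR,4R,5R,7aS)-4-{[(4-methoxyphenyl)methoxy]methyl}-3a-methyl-2-[(trimethylsilyl)oxy]-3a,4,5,6,7,7a-hexahydro-1H-inden-5-yl]oxy}dimethylsilane
Conditions: Me2CuLi (MeLi, CuI), TMSCl, THF, −78 → −30 °C; Et3N, pentane, cold aq. NaHCO3; used crude
Reagents that add atoms: methyllithium, C[Li] (used as lithium dimethylcuprate, [Li+].C[Cu-]C); chlorotrimethylsilane, C[Si](C)(C)Cl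
Why: Chlorosilane-accelerated Gilman conjugate addition delivers methyl to C5 on the face of H10, the course leading to the cis-fused hydrindane that is the usual outcome for such bicyclic enones, and O-silylation of the enolate as it forms locks the enol double bond between C6 and C8.

**Step 8**
Reactants: 12 tert-butyl{[(3aR,4R,5R,7aS)-4-{[(4-methoxyphenyl)methoxy]methyl}-3a-methyl-2-[(trimethylsilyl)oxy]-3a,4,5,6,7,7a-hexahydro-1H-inden-5-yl]oxy}dimethylsilane
Product: 14 (4aR,5R,6R,8aS)-3-bromo-6-[(tert-butyldimethylsilyl)oxy]-5-{[(4-methoxyphenyl)methoxy]methyl}-4a-methyl-4a,5,6,7,8,8a-hexahydronaphthalen-2(1H)-one, via dibromocyclopropane 13 (not isolated)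
Conditions: CHBr3, KOt-Bu, pentane, −30 °C; cold filtration; then pyridine, toluene, 60 °C
Reagents that add atoms: bromoform, BrC(Br)Br
Why: Dibromocarbene, formed by α-elimination from bromoform, adds as an electrophile across the electron-rich C6=C8 enol ether from the convex face of the cis-hydrindene to give the 7,7-dibromo-8-silyloxy cyclopropane 13. The endo bromide then ionises with concerted disrotatory cleavage of the old C6–C8 bond (cyclopropyl-to-allyl cation opening, assisted by the silyloxy oxygen), and transfer of the silyl group to bromide leaves the C8 ketone conjugated with the new C6=C7(Br) alkene. The closest known reaction type is the dihalocarbene ring enlargement of cyclic trimethylsilyl enol ethers to 2-halocycloalk-2-enones. Ring B is therefore not closed by a cyclisation: it arises by one-carbon insertion, a [2+1] cheletropic addition followed by two-electron electrocyclic opening, which forms C6–C7 and C7–C8 and turns the five-membered ring into the six-membered one. No stereocentre is created, because both cyclopropane carbons end as sp2 centres and C3, C4, C5 and C10 are not touched. The step needs regioselectivity (insertion between C6 and C8, not C8 and C9), fixed by the position of the enol ether set in step 7, and chemoselectivity, secured because this is the only nucleophilic alkene in 12, while pyridine buffers the bromosilane so that the PMB and TBS ethers survive.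

**Step 9**
Reactants: 14 (4aR,5R,6R,8aS)-3-bromo-6-[(tert-butyldimethylsilyl)oxy]-5-{[(4-methoxyphenyl)methoxy]methyl}-4a-methyl-4a,5,6,7,8,8a-hexahydronaphthalen-2(1H)-one
Product: 15 (4aR,5R,6R,8aS)-3-bromo-6-[(tert-butyldimethylsilyl)oxy]-5-(hydroxymethyl)-4a-methyl-4a,5,6,7,8,8a-hexahydronaphthalen-2(1H)-one
Conditions: DDQ, CH2Cl2/pH 7 buffer, 0 °C
Reagents that add atoms: none
Why: Oxidative PMB cleavage with DDQ (benzylic hydride abstraction from the electron-rich arene, then hydrolysis of the oxocarbenium ion) frees the C15 alcohol and leaves the silyl ether and the bromoenone untouched.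

**Step 10**
Reactants: 15 (4aR,5R,6R,8aS)-3-bromo-6-[(tert-butyldimethylsilyl)oxy]-5-(hydroxymethyl)-4a-methyl-4a,5,6,7,8,8a-hexahydronaphthalen-2(1H)-one
Product: 16 (1S,2R,4aS,8aR)-7-bromo-2-[(tert-butyldimethylsilyl)oxy]-8a-methyl-6-oxo-1,2,3,4,4a,5,6,8a-octahydronaphthalene-1-carbaldehyde
Conditions: Dess–Martin periodinane, NaHCO3, CH2Cl2, 0 °C → rt
Reagents that add atoms: none
Why: Dess–Martin oxidation converts the hindered primary alcohol into the aldehyde under buffered, non-basic conditions that should neither epimerise C4 nor eliminate the β-silyloxy group.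

**Step 11**
Reactants: 16 (1S,2R,4aS,8aR)-7-bromo-2-[(tert-butyldimethylsilyl)oxy]-8a-methyl-6-oxo-1,2,3,4,4a,5,6,8a-octahydronaphthalene-1-carbaldehyde
Product: 17 (1S,2R,4aS,8aR)-7-bromo-2-[(tert-butyldimethylsilyl)oxy]-8a-methyl-6-oxo-1,2,3,4,4a,5,6,8a-octahydronaphthalene-1-carboxylic acid
Conditions: NaClO2, NaH2PO4, 2-methylbut-2-ene, t-BuOH/H2O, 0 °C → rt
Reagents that add atoms: sodium chlorite, [Na+].[O-]Cl=O
Why: Pinnick (chlorite) oxidation takes the aldehyde to the acid at mildly acidic pH with 2-methylbut-2-ene as hypochlorite scavenger, so C4 keeps its configuration.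

**Step 12**
Reactants: 17 (1S,2R,4aS,8aR)-7-bromo-2-[(tert-butyldimethylsilyl)oxy]-8a-methyl-6-oxo-1,2,3,4,4a,5,6,8a-octahydronaphthalene-1-carboxylic acid
Product: 18 methyl (1S,2R,4aS,8aR)-7-bromo-2-[(tert-butyldimethylsilyl)oxy]-8a-methyl-6-oxo-1,2,3,4,4a,5,6,8a-octahydronaphthalene-1-carboxylate
Conditions: TMSCHN2, toluene/MeOH, 0 °C
Reagents that add atoms: (trimethylsilyl)diazomethane, C[Si](C)(C)C=[N+]=[N-]
Why: Esterification with (trimethylsilyl)diazomethane (protonation of the diazo carbon by the acid, then alkylation of the carboxylate) gives the C15 methyl ester under neutral conditions.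

**Step 13**
Reactants: 18 methyl (1S,2R,4aS,8aR)-7-bromo-2-[(tert-butyldimethylsilyl)oxy]-8a-methyl-6-oxo-1,2,3,4,4a,5,6,8a-octahydronaphthalene-1-carboxylate; 19 methyl 2-chloropropanoate (racemic)
Product: 20 methyl (1S,2R,4aS,8aS)-2-[(tert-butyldimethylsilyl)oxy]-7-[(2S)-1-methoxy-1-oxopropan-2-yl]-8a-methyl-6-oxo-1,2,3,4,4a,5,6,8a-octahydronaphthalene-1-carboxylate
Conditions: NiBr2·diglyme (10 mol %), chiral 4,4′-di(heptan-4-yl)-2,2′-bi(oxazoline) (antipode selected for 11S), Mn powder, NaI, DMA, 0 °C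
Reagents that add atoms: none
Why: Proposed new method: Ni(0) bearing the chiral bi(oxazoline) should add oxidatively to the C7–Br bond of the electron-poor bromoenone, the alkenylnickel(II) captures the planar α-ester radical that nickel(I) generates from either enantiomer of 19 by chlorine abstraction (Mn as terminal reductant), and reductive elimination from the chiral nickel(III) species forms C7–C11 and sets C11 as S by catalyst control whatever the configuration of the chloride, the electrophilic radical being polarity-mismatched for addition to the enone; the closest known reaction types are the nickel/bis(oxazoline)-catalysed enantioconvergent reductive couplings of alkenyl bromides with benzylic chlorides and of aryl iodides with α-chloro esters, which have not been shown with a 2-bromoenone.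

**Step 14**
Reactants: 20 methyl (1S,2R,4aS,8aS)-2-[(tert-butyldimethylsilyl)oxy]-7-[(2S)-1-methoxy-1-oxopropan-2-yl]-8a-methyl-6-oxo-1,2,3,4,4a,5,6,8a-octahydronaphthalene-1-carboxylate
Product: 21 methyl (1S,2R,4aS,8aS)-2-hydroxy-7-[(2S)-1-methoxy-1-oxopropan-2-yl]-8a-methyl-6-oxo-1,2,3,4,4a,5,6,8a-octahydronaphthalene-1-carboxylate
Conditions: HF·pyridine, THF/pyridine, 0 °C → rt
Reagents that add atoms: none
Why: Fluoride-mediated desilylation with buffered HF·pyridine removes the TBS group under acidic conditions that should leave the base-sensitive C11 and C4 centres and both esters intact.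

**Step 15**
Reactants: 21 methyl (1S,2R,4aS,8aS)-2-hydroxy-7-[(2S)-1-methoxy-1-oxopropan-2-yl]-8a-methyl-6-oxo-1,2,3,4,4a,5,6,8a-octahydronaphthalene-1-carboxylate; 22 angelic acid
Product: 24 methyl (1S,2R,4aS,8aS)-7-[(2S)-1-methoxy-1-oxopropan-2-yl]-8a-methyl-2-{[(2Z)-2-methylbut-2-enoyl]oxy}-6-oxo-1,2,3,4,4a,5,6,8a-octahydronaphthalene-1-carboxylate, via mixed anhydride 23 (not isolated)
Conditions: 2,4,6-trichlorobenzoyl chloride, Et3N, toluene, rt; then 21, 75 °C
Reagents that add atoms: none
Why: Yamaguchi-type esterification through the mixed 2,4,6-trichlorobenzoic anhydride 23 without DMAP acylates the equatorial C3 hydroxyl with retention at C3 and is the established way to introduce an angelate without Z-to-E isomerisation.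

**Compound list**

1 | 2-[(4-methoxyphenyl)methoxy]acetaldehyde | O=CCOCc1ccc(OC)cc1 | starting material
2 | ethynylmagnesium bromide | C#C[Mg]Br | starting material
3 | rac-1-[(4-methoxyphenyl)methoxy]but-3-yn-2-ol | C#CC(O)COCc1ccc(OC)cc1 | intermediate
4 | (2S)-1-[(4-methoxyphenyl)methoxy]but-3-yn-2-ol | C#C[C@H](O)COCc1ccc(OC)cc1 | intermediate
5 | (2S)-1-[(4-methoxyphenyl)methoxy]but-3-yn-2-yl methanesulfonate | C#C[C@H](OS(C)(=O)=O)COCc1ccc(OC)cc1 | intermediate
6 | pent-4-enal | C=CCCC=O | starting material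
7 | (P)-ethyl{4-[(4-methoxyphenyl)methoxy]buta-1,2-dien-1-yl}zinc (allenylzinc, not isolated) | [H]C([Zn]CC)=[C@]=C([H])COCc1ccc(OC)cc1 | intermediate
8 | (5R,6R)-6-{[(4-methoxyphenyl)methoxy]methyl}oct-1-en-7-yn-5-ol | C#C[C@H](COCc1ccc(OC)cc1)[C@H](O)CCC=C | intermediate
9 | tert-butyl{[(5R,6R)-6-{[(4-methoxyphenyl)methoxy]methyl}oct-1-en-7-yn-5-yl]oxy}dimethylsilane | C#C[C@H](COCc1ccc(OC)cc1)[C@H](O[Si](C)(C)C(C)(C)C)CCC=C | intermediate
10 | hexacarbonyldicobalt complex of the alkyne of 9 (not isolated) | [CH]12[Co]3(=C=O)(=C=O)(=C=O)[Co]1(=C=O)(=C=O)(=C=O)[C]23[C@H](COCc1ccc(OC)cc1)[C@H](O[Si](C)(C)C(C)(C)C)CCC=C | intermediate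
11 | (4R,5R,7aS)-5-[(tert-butyldimethylsilyl)oxy]-4-{[(4-methoxyphenyl)methoxy]methyl}-1,4,5,6,7,7a-hexahydro-2H-inden-2-one | CC(C)(C)[Si](C)(C)O[C@@H]1CC[C@H]2CC(=O)C=C2[C@@H]1COCc1ccc(OC)cc1 | intermediate
12 | tert-butyl{[(3aR,4R,5R,7aS)-4-{[(4-methoxyphenyl)methoxy]methyl}-3a-methyl-2-[(trimethylsilyl)oxy]-3a,4,5,6,7,7a-hexahydro-1H-inden-5-yl]oxy}dimethylsilane (cis-hydrindanone trimethylsilyl enol ether) | CC(C)(C)[Si](C)(C)O[C@@H]1CC[C@H]2CC(O[Si](C)(C)C)=C[C@@]2(C)[C@@H]1COCc1ccc(OC)cc1 | intermediate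
13 | dibromocyclopropane adduct of 12 (CBr2 bridging C6 and C8 on the face of the angular methyl; not isolated) | CC(C)(C)[Si](C)(C)O[C@@H]1CC[C@H]2C[C@]3(O[Si](C)(C)C)C(Br)(Br)[C@@H]3[C@@]2(C)[C@@H]1COCc1ccc(OC)cc1 | intermediate
14 | (4aR,5R,6R,8aS)-3-bromo-6-[(tert-butyldimethylsilyl)oxy]-5-{[(4-methoxyphenyl)methoxy]methyl}-4a-methyl-4a,5,6,7,8,8a-hexahydronaphthalen-2(1H)-one | CC(C)(C)[Si](C)(C)O[C@@H]1CC[C@H]2CC(=O)C(Br)=C[C@@]2(C)[C@@H]1COCc1ccc(OC)cc1 | intermediate
15 | (4aR,5R,6R,8aS)-3-bromo-6-[(tert-butyldimethylsilyl)oxy]-5-(hydroxymethyl)-4a-methyl-4a,5,6,7,8,8a-hexahydronaphthalen-2(1H)-one | CC(C)(C)[Si](C)(C)O[C@@H]1CC[C@H]2CC(=O)C(Br)=C[C@@]2(C)[C@@H]1CO | intermediate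
16 | (1S,2R,4aS,8aR)-7-bromo-2-[(tert-butyldimethylsilyl)oxy]-8a-methyl-6-oxo-1,2,3,4,4a,5,6,8a-octahydronaphthalene-1-carbaldehyde | CC(C)(C)[Si](C)(C)O[C@@H]1CC[C@H]2CC(=O)C(Br)=C[C@@]2(C)[C@@H]1C=O | intermediate
17 | (1S,2R,4aS,8aR)-7-bromo-2-[(tert-butyldimethylsilyl)oxy]-8a-methyl-6-oxo-1,2,3,4,4a,5,6,8a-octahydronaphthalene-1-carboxylic acid | CC(C)(C)[Si](C)(C)O[C@@H]1CC[C@H]2CC(=O)C(Br)=C[C@@]2(C)[C@@H]1C(=O)O | intermediate
18 | methyl (1S,2R,4aS,8aR)-7-bromo-2-[(tert-butyldimethylsilyl)oxy]-8a-methyl-6-oxo-1,2,3,4,4a,5,6,8a-octahydronaphthalene-1-carboxylate | CC(C)(C)[Si](C)(C)O[C@@H]1CC[C@H]2CC(=O)C(Br)=C[C@@]2(C)[C@@H]1C(=O)OC | intermediate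
19 | methyl 2-chloropropanoate (racemic) | CC(Cl)C(=O)OC | starting material
20 | methyl (1S,2R,4aS,8aS)-2-[(tert-butyldimethylsilyl)oxy]-7-[(2S)-1-methoxy-1-oxopropan-2-yl]-8a-methyl-6-oxo-1,2,3,4,4a,5,6,8a-octahydronaphthalene-1-carboxylate | CC(C)(C)[Si](C)(C)O[C@@H]1CC[C@H]2CC(=O)C([C@H](C)C(=O)OC)=C[C@@]2(C)[C@@H]1C(=O)OC | intermediate
21 | methyl (1S,2R,4aS,8aS)-2-hydroxy-7-[(2S)-1-methoxy-1-oxopropan-2-yl]-8a-methyl-6-oxo-1,2,3,4,4a,5,6,8a-octahydronaphthalene-1-carboxylate | O[C@@H]1CC[C@H]2CC(=O)C([C@H](C)C(=O)OC)=C[C@@]2(C)[C@@H]1C(=O)OC | intermediate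
22 | angelic acid, (2Z)-2-methylbut-2-enoic acid | C/C=C(/C)C(=O)O | starting material
23 | (2Z)-2-methylbut-2-enoic 2,4,6-trichlorobenzoic anhydride (not isolated) | C/C=C(/C)C(=O)OC(=O)c1c(Cl)cc(Cl)cc1Cl | intermediate
24 | methyl (1S,2R,4aS,8aS)-7-[(2S)-1-methoxy-1-oxopropan-2-yl]-8a-methyl-2-{[(2Z)-2-methylbut-2-enoyl]oxy}-6-oxo-1,2,3,4,4a,5,6,8a-octahydronaphthalene-1-carboxylate (CNP0265265.1) | C/C=C(/C)C(=O)O[C@@H]1CC[C@H]2CC(=O)C([C@H](C)C(=O)OC)=C[C@@]2(C)[C@@H]1C(=O)OC | target

**Step count**

Total: 15 steps. Longest linear sequence: 15 steps (1 → 24).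

**Steps most likely to fail**

Step 13. Oxidative addition and radical capture at the α-branched, electron-poor alkenyl bromide may be slow, so that protodebromination or homocoupling competes, and catalyst control at C11 may be insufficient. The fallback uses known chemistry and sets out from 18. Palladium-catalysed Negishi-type coupling (Pd(dba)2, Q-Phos, THF, rt) with the Reformatsky reagent bromo(1-methoxy-1-oxopropan-2-yl)zinc F1, made from methyl 2-bromopropanoate and zinc, should give 20 together with its C11 epimer, methyl (1S,2R,4aS,8aS)-2-[(tert-butyldimethylsilyl)oxy]-7-[(2R)-1-methoxy-1-oxopropan-2-yl]-8a-methyl-6-oxo-1,2,3,4,4a,5,6,8a-octahydronaphthalene-1-carboxylate F2. The two are diastereomers and would be separated by chromatography; F2 would be re-equilibrated at its acidic C11–H with catalytic DBU and separated again. The route is rejoined at 20.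

Step 6. Ring closure may go through the competing chair with the C3 silyloxy group axial, giving the C10 epimer, and the unactivated 1,7-enyne may cyclise sluggishly. The fallback sets out from 9 and replaces steps 6 and 7.
- C-Silylation (n-BuLi, TMSCl, THF, −78 °C) gives tert-butyl{[(5R,6R)-6-{[(4-methoxyphenyl)methoxy]methyl}-8-(trimethylsilyl)oct-1-en-7-yn-5-yl]oxy}dimethylsilane F3.
- Complexation with Co2(CO)8 gives its hexacarbonyldicobalt complex F4, and Pauson–Khand cyclisation under the step 6 conditions gives (4R,5R,7aS)-5-[(tert-butyldimethylsilyl)oxy]-4-{[(4-methoxyphenyl)methoxy]methyl}-3-(trimethylsilyl)-1,4,5,6,7,7a-hexahydro-2H-inden-2-one F5. Allylic 1,3-strain between the silyl group and an equatorial C4 substituent forces the CH2OPMB arm axial in the closing chair, and so places H10 cis to it.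
- Methyl cuprate addition to this activated α-silyl enone (Me2CuLi, THF, −78 → −20 °C; NH4Cl) gives the cis-fused 3-(trimethylsilyl) ketone F6.
- Heating F6 in toluene at 110 °C induces a Brook-type 1,3 carbon-to-oxygen silyl shift, which delivers the C6=C8 enol ether regiospecifically under neutral conditions. The route is rejoined at 12.

Step 15. Acylation of the C3 hydroxyl next to the axial C4 ester may be incomplete, and prolonged heating with amine may isomerise the angeloyl unit to its E isomer or epimerise C11. The fallback sets out from 21. Esterification with 2-[bis(2,2,2-trifluoroethoxy)phosphoryl]propanoic acid (DCC, DMAP cat., CH2Cl2, 0 °C) gives the phosphonopropanoate ester of 21, F7. Still–Gennari olefination (KHMDS, 18-crown-6, THF, −78 °C; acetaldehyde) then builds the Z-2-methylbut-2-enoate on the oxygen that is already acylated; the phosphonate C–H is by far the most acidic site, so one equivalent of base should spare C11. The route is rejoined at 24.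

**Further compounds**

F1 | step 13 | bromo(1-methoxy-1-oxopropan-2-yl)zinc (Reformatsky reagent) | COC(=O)C(C)[Zn]Br
F2 | step 13 | methyl (1S,2R,4aS,8aS)-2-[(tert-butyldimethylsilyl)oxy]-7-[(2R)-1-methoxy-1-oxopropan-2-yl]-8a-methyl-6-oxo-1,2,3,4,4a,5,6,8a-octahydronaphthalene-1-carboxylate (C11 epimer of 20) | CC(C)(C)[Si](C)(C)O[C@@H]1CC[C@H]2CC(=O)C([C@@H](C)C(=O)OC)=C[C@@]2(C)[C@@H]1C(=O)OC
F3 | step 6 | tert-butyl{[(5R,6R)-6-{[(4-methoxyphenyl)methoxy]methyl}-8-(trimethylsilyl)oct-1-en-7-yn-5-yl]oxy}dimethylsilane | C[Si](C)(C)C#C[C@H](COCc1ccc(OC)cc1)[C@H](O[Si](C)(C)C(C)(C)C)CCC=C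
F4 | step 6 | hexacarbonyldicobalt complex of the alkyne of F3 | C[Si](C)(C)[C]12[Co]3(=C=O)(=C=O)(=C=O)[Co]1(=C=O)(=C=O)(=C=O)[C]23[C@H](COCc1ccc(OC)cc1)[C@H](O[Si](C)(C)C(C)(C)C)CCC=C
F5 | step 6 | (4R,5R,7aS)-5-[(tert-butyldimethylsilyl)oxy]-4-{[(4-methoxyphenyl)methoxy]methyl}-3-(trimethylsilyl)-1,4,5,6,7,7a-hexahydro-2H-inden-2-one | CC(C)(C)[Si](C)(C)O[C@@H]1CC[C@H]2CC(=O)C([Si](C)(C)C)=C2[C@@H]1COCc1ccc(OC)cc1
F6 | step 6 | cis-fused 5-[(tert-butyldimethylsilyl)oxy]-4-{[(4-methoxyphenyl)methoxy]methyl}-3a-methyl-3-(trimethylsilyl)octahydro-2H-inden-2-one (either C3 epimer) | CC(C)(C)[Si](C)(C)O[C@@H]1CC[C@H]2CC(=O)C([Si](C)(C)C)[C@@]2(C)[C@@H]1COCc1ccc(OC)cc1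
F7 | step 15 | 2-[bis(2,2,2-trifluoroethoxy)phosphoryl]propanoate ester of 21 at O3 (either configuration at the phosphonate carbon) | CC(P(=O)(OCC(F)(F)F)OCC(F)(F)F)C(=O)O[C@@H]1CC[C@H]2CC(=O)C([C@H](C)C(=O)OC)=C[C@@]2(C)[C@@H]1C(=O)OC
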